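The route rests on removing arene A (C4a', C5', C6', C7', C8', C8a') from the quinone half. That half is a naphthazarin, whose two rings swap quinone and benzenoid roles by proton shift. The ring carrying the C2' ethyl group and the C3' ether oxygen can therefore travel as a simple benzene, and the C5',C6',C8'-oxygenated ring is grown last. A single Dötz benzannulation forms C7'–C8', C5'–C6' and C4a'–C5' and brings in the three oxygens with carbon monoxide, ethoxyacetylene and the carbene methoxy group. Its precursor is an aryl(methoxy)carbene pentacarbonylchromium complex that already holds the hindered C2–O–C3' ether to enantiopure, saturated, silyl-protected fragment B.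

Key step: step 14

Assumption: the target is drawn as one prototropic tautomer of a naphthazarin. The tautomer with the quinone in ring A is the same substance.

Locants: unprimed C1–C8a belong to the trione half (fragment B) and primed C1'–C8a' to the quinone half, and they are kept for all intermediates. "B(TES)3" means the (1S,2S,3S,4S)-2-ethyl-5,6,8-trimethoxy-1,3,4-tris(triethylsilyloxy)-1,2,3,4-tetrahydronaphthalen-2-yl group, bonded through C2.

Design points:
- **Alkoxide partner.** The tertiary alkoxide is used while C1 is still a ketone, because a silyl ether on the neighbouring oxygen would migrate onto the alkoxide.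
- **Haloquinone.** The halogen must sit next to ethyl. Halogenation of ethylhydroquinone derivatives goes para to ethyl, so the pattern is made by directed lithiation instead.
- **Bromine.** It enters as bromide on the quinone. An electrophilic bromination would compete with C7–H and C3=C4 of fragment B.
- **Alkene.** C3=C4 is dihydroxylated before any metalation, because a 1,2-dioxygenated 1,2-dihydronaphthalene aromatises easily by loss of aryloxide.
- **Temporary centres.** The carbinol centres at C1, C3 and C4 all end as ketones. They are drawn as the expected major isomers, and any epimer converges.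

Step 1
Reactants: 1 2,4,5-trimethoxybenzoic acid
Product: 3 N,N-diethyl-2,4,5-trimethoxybenzamide, via acid chloride 2 (not isolated)
Conditions: (COCl)2, DMF (cat.), CH2Cl2, 0 °C → rt; then Et2NH (3 equiv), 0 °C
Reagents that add atoms: diethylamine CCNCC
Why: Amide formation through the acid chloride (nucleophilic acyl substitution) installs the tertiary amide that serves first as metalation director and later as the C1 acyl donor.

Step 2
Reactants: 3 N,N-diethyl-2,4,5-trimethoxybenzamide; 4 (E)-1-bromopent-2-ene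
Product: 7 N,N-diethyl-3,4,6-trimethoxy-2-[(2E)-pent-2-en-1-yl]benzamide, via aryllithium 5 (not isolated), via arylzinc chloride 6 (not isolated)
Conditions: s-BuLi, TMEDA, THF, −78 °C; ZnCl2, −78 → 0 °C; 4, Pd(PPh3)4 (5 mol %), rt
Reagents that add atoms: none
Why: Directed ortho-metalation removes the only proton flanked by the amide and a methoxy group (future C4a), and Negishi coupling of the arylzinc through a π-allylpalladium intermediate joins the unsubstituted allyl terminus, which keeps the pentenyl chain linear.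

Step 3
Reactants: 7 N,N-diethyl-3,4,6-trimethoxy-2-[(2E)-pent-2-en-1-yl]benzamide
Product: 8 2-ethyl-5,6,8-trimethoxynaphthalen-1-ol
Conditions: LiN(i-Pr)2 (2.2 equiv), THF, −78 °C → rt; 1 M HCl
Reagents that add atoms: none
Why: In this anionic benzannulation of an ortho-allylbenzamide the benzylic-allylic CH2 is deprotonated, the ethyl-bearing terminus of the allyl anion acylates on the neighbouring amide (C1–C2 bond), and loss of diethylamide followed by enolisation gives the naphthol.

Step 4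
Reactants: 8 2-ethyl-5,6,8-trimethoxynaphthalen-1-ol
Product: 9 (2R)-2-ethyl-2-hydroxy-5,6,8-trimethoxynaphthalen-1(2H)-one
Conditions: enantiopure axially chiral bis(iodyl)biaryl reagent (0.6 equiv), THF, 0 °C → rt; aq. NaHCO3; recrystallisation
Reagents that add atoms: 2,2'-diiodyl-4,4',6,6'-tetramethylbiphenyl-3,3'-dicarboxylic acid in its cyclic bis(benziodoxolone oxide) form, single atropisomer Cc1cc(C)c2C(=O)OI(=O)(O)c2c1-c1c(C)cc(C)c2C(=O)OI(=O)(O)c12
Why: Hydroxylative phenol dearomatisation with a pentavalent-iodine reagent of the IBX type binds the naphthol oxygen to iodine and passes an iodyl oxygen to the only available ortho carbon C2, a reaction known for 2-alkyl-1-naphthols; the biaryl axis of the reagent selects the face, the atropisomer is chosen so that C2 is R, and crystallisation should raise the enantiomeric purity.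

Step 5
Reactants: 10 2-fluoro-1,4-dimethoxybenzene; 11 iodoethane
Product: 13 2-ethyl-3-fluoro-1,4-dimethoxybenzene, via aryllithium 12 (not isolated)
Conditions: n-BuLi, THF, −78 °C; 11, −78 → −20 °C
Reagents that add atoms: none
Why: Directed ortho-lithiation takes the proton between fluorine and methoxy, the most acidic site, and alkylation with 11 places ethyl next to fluorine.

Step 6
Reactants: 13 2-ethyl-3-fluoro-1,4-dimethoxybenzene
Product: 14 2-ethyl-3-fluoro-1,4-benzoquinone
Conditions: (NH4)2Ce(NO3)6, MeCN/H2O, 0 °C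
Reagents that add atoms: water O
Why: Oxidative demethylation of a hydroquinone dimethyl ether by tetravalent cerium gives the quinone, the carbonyl oxygens coming from water.

Step 7
Reactants: 9 (2R)-2-ethyl-2-hydroxy-5,6,8-trimethoxynaphthalen-1(2H)-one; 14 2-ethyl-3-fluoro-1,4-benzoquinone
Product: 16 2-ethyl-3-{[(2R)-2-ethyl-5,6,8-trimethoxy-1-oxo-1,2-dihydronaphthalen-2-yl]oxy}-1,4-benzoquinone, via potassium alkoxide 15 (not isolated)
Conditions: 9, KN(SiMe3)2, THF, −78 °C; added to 14 (1.5 equiv), THF, −78 → −30 °C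
Reagents that add atoms: none
Why: Nucleophilic vinylic substitution (addition–elimination) on a haloquinone, a vinylogous acyl fluoride: fluorine makes its own carbon the hardest electrophilic site and leaves irreversibly, and the C2–O bond of 9 is not touched, so the configuration is retained.

Step 8
Reactants: 16 2-ethyl-3-{[(2R)-2-ethyl-5,6,8-trimethoxy-1-oxo-1,2-dihydronaphthalen-2-yl]oxy}-1,4-benzoquinone
Product: 17 (2R)-2-(4-bromo-2-ethyl-3,6-dihydroxyphenoxy)-2-ethyl-5,6,8-trimethoxynaphthalen-1(2H)-one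
Conditions: HBr (33 % in AcOH, 1.05 equiv), CH2Cl2, −20 °C
Reagents that add atoms: hydrogen bromide Br
Why: Conjugate addition of HBr to a quinone followed by enolisation: the ether oxygen turns C1'=O into a vinylogous ester, so C4'=O is the activating carbonyl and bromide adds at its β-carbon C8a', para to the ether, while bromine delivered as a nucleophile ignores C7–H and C3=C4 of fragment B.

Step 9
Reactants: 17 (2R)-2-(4-bromo-2-ethyl-3,6-dihydroxyphenoxy)-2-ethyl-5,6,8-trimethoxynaphthalen-1(2H)-one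
Product: 18 (2R)-2-(4-bromo-2-ethyl-3,6-dimethoxyphenoxy)-2-ethyl-5,6,8-trimethoxynaphthalen-1(2H)-one
Conditions: MeI, K2CO3, DMF, rt, argon
Reagents that add atoms: iodomethane CI
Why: Williamson methylation caps both phenols under argon, and the non-enolisable ketone is inert to the mild base.

Step 10
Reactants: 18 (2R)-2-(4-bromo-2-ethyl-3,6-dimethoxyphenoxy)-2-ethyl-5,6,8-trimethoxynaphthalen-1(2H)-one
Product: 19 (2R,3S,4S)-2-(4-bromo-2-ethyl-3,6-dimethoxyphenoxy)-2-ethyl-3,4-dihydroxy-5,6,8-trimethoxy-3,4-dihydronaphthalen-1(2H)-one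
Conditions: K2OsO4·2H2O (5 mol %), NMO, acetone/H2O, rt
Reagents that add atoms: N-methylmorpholine N-oxide C[N+]1([O-])CCOCC1; water O
Why: Catalytic osmium tetroxide syn-dihydroxylation with NMO as reoxidant should approach C3=C4 anti to the allylic aryloxy group (steric and stereoelectronic preferences agree), giving the 3S,4S cis-diol, and both centres are erased later.

Step 11
Reactants: 19 (2R,3S,4S)-2-(4-bromo-2-ethyl-3,6-dimethoxyphenoxy)-2-ethyl-3,4-dihydroxy-5,6,8-trimethoxy-3,4-dihydronaphthalen-1(2H)-one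
Product: 20 (1S,2S,3S,4S)-2-(4-bromo-2-ethyl-3,6-dimethoxyphenoxy)-2-ethyl-5,6,8-trimethoxy-1,2,3,4-tetrahydronaphthalene-1,3,4-triol
Conditions: NaBH4, CeCl3·7H2O, MeOH/THF, −20 °C
Reagents that add atoms: none
Why: Luche reduction is fast and barely basic, so retro-aldol opening of the β-hydroxy ketone is avoided; hydride is expected on the face opposite the aryloxy group, helped by the C3 alkoxyborohydride, to give 1S, a centre that is erased later (the C2 descriptor changes only because the priorities change).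

Step 12
Reactants: 20 (1S,2S,3S,4S)-2-(4-bromo-2-ethyl-3,6-dimethoxyphenoxy)-2-ethyl-5,6,8-trimethoxy-1,2,3,4-tetrahydronaphthalene-1,3,4-triol
Product: 21 1-bromo-3-ethyl-2,5-dimethoxy-4-[B(TES)3-oxy]benzene
Conditions: Et3SiOTf (4 equiv), 2,6-lutidine, CH2Cl2, −40 → 0 °C
Reagents that add atoms: triethylsilyl trifluoromethanesulfonate CC[Si](CC)(CC)OS(=O)(=O)C(F)(F)F
Why: Silylation with the triflate reaches all three hindered secondary alcohols in one operation, and triethylsilyl ethers survive organolithium and chromium chemistry yet leave under mild fluoride.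

Step 13
Reactants: 21 1-bromo-3-ethyl-2,5-dimethoxy-4-[B(TES)3-oxy]benzene; 22 hexacarbonylchromium Cr(CO)6
Product: 25 pentacarbonyl{[3-ethyl-2,5-dimethoxy-4-(B(TES)3-oxy)phenyl](methoxy)carbene}chromium, via aryllithium 23 (not isolated), via lithium acylchromate 24 (not isolated)
Conditions: n-BuLi, Et2O, −78 °C; 22, −78 °C → rt; evaporate; MeOTf, CH2Cl2, 0 °C
Reagents that add atoms: methyl trifluoromethanesulfonate COS(=O)(=O)C(F)(F)F
Why: Fischer carbene synthesis: bromine–lithium exchange, faster at −78 °C than any deprotonation, then addition of the aryllithium to a carbonyl ligand of 22 and O-methylation of the acylchromate.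

Step 14
Reactants: 25 pentacarbonyl{[3-ethyl-2,5-dimethoxy-4-(B(TES)3-oxy)phenyl](methoxy)carbene}chromium; 26 ethoxyacetylene
Product: 28 6'-ethoxy-2'-ethyl-1',4',8'-trimethoxy-3'-[B(TES)3-oxy]naphthalen-5'-ol, via tricarbonylchromium naphthol complex 27 (not isolated)
Conditions: 26 (3 equiv), t-BuOMe, 55 °C, argon; then MeCN, 40 °C
Reagents that add atoms: none
Why: Thermal loss of one cis carbonyl ligand (helped by transient chelation of the C1' methoxy group) opens a site for 26, which inserts into the Cr=C bond with its CH terminus bonding to the carbene carbon C8', and migration of a carbonyl ligand onto the new ethoxy-bearing carbene carbon C6' gives a chromium-bound dienylketene (C5'–C6'). Ring A closes by six-electron electrocyclisation of that ketene, C5' bonding to the only free ortho carbon C4a', and enolisation gives the 4-methoxy-1-naphthol as its Cr(CO)3 complex 27, from which acetonitrile strips the metal. The closest known reaction type is the Dötz benzannulation of ortho-methoxyaryl(methoxy)carbene pentacarbonylchromium complexes with terminal alkynes, for which 1-alkoxyalkynes are documented but rare partners. No stereocentre is formed, and the four stereocentres of fragment B are remote and untouched. The selectivity needed is the alkyne orientation: the steric rule (substituted alkyne carbon next to the carbonyl-derived carbon) and the ynol ether polarity (nucleophilic CH carbon to the electrophilic carbene carbon) point the same way and put ethoxy on C6'. Saturated, silyl-protected C1, C3 and C4 take away the aromatisation-prone allylic ether and any alkene that could compete for the metal.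

Step 15
Reactants: 28 6'-ethoxy-2'-ethyl-1',4',8'-trimethoxy-3'-[B(TES)3-oxy]naphthalen-5'-ol
Product: 29 6'-ethoxy-2'-ethyl-1',4'-dimethoxy-3'-[B(TES)3-oxy]naphthalene-5',8'-dione
Conditions: PhI(OAc)2, MeCN/H2O, 0 °C
Reagents that add atoms: water O
Why: Hypervalent-iodine oxidation of a 4-methoxy-1-naphthol to the 1,4-quinone needs a free phenol for ligand exchange, so water attacks C8', methanol leaves, and the para-dimethoxy arene of fragment B is spared.

Step 16
Reactants: 29 6'-ethoxy-2'-ethyl-1',4'-dimethoxy-3'-[B(TES)3-oxy]naphthalene-5',8'-dione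
Product: 30 6'-ethoxy-2'-ethyl-1',4'-dimethoxy-3'-{[(1S,2S,3S,4S)-2-ethyl-1,3,4-trihydroxy-5,6,8-trimethoxy-1,2,3,4-tetrahydronaphthalen-2-yl]oxy}naphthalene-5',8'-dione
Conditions: Et3N·3HF, THF, rt
Reagents that add atoms: none
Why: Fluoride-driven cleavage of the three Si–O bonds runs under nearly neutral conditions that neither ionise the benzylic carbinols nor harm the ethoxyquinone.

Step 17
Reactants: 30 6'-ethoxy-2'-ethyl-1',4'-dimethoxy-3'-{[(1S,2S,3S,4S)-2-ethyl-1,3,4-trihydroxy-5,6,8-trimethoxy-1,2,3,4-tetrahydronaphthalen-2-yl]oxy}naphthalene-5',8'-dione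
Product: 31 (2S)-2-[(6'-ethoxy-2'-ethyl-1',4'-dimethoxy-5',8'-dioxo-5',8'-dihydronaphthalen-3'-yl)oxy]-2-ethyl-5,6,8-trimethoxynaphthalene-1,3,4(2H)-trione
Conditions: IBX (6 equiv), DMSO, rt
Reagents that add atoms: none
Why: IBX oxidation takes all three secondary alcohols to ketones and is known to turn 1,2-diols into 1,2-diketones without C–C cleavage; the neutral medium avoids retro-aldol or retro-Claisen opening, and quaternary C2 cannot epimerise.

Step 18
Reactants: 31 (2S)-2-[(6'-ethoxy-2'-ethyl-1',4'-dimethoxy-5',8'-dioxo-5',8'-dihydronaphthalen-3'-yl)oxy]-2-ethyl-5,6,8-trimethoxynaphthalene-1,3,4(2H)-trione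
Product: 33 CNP0325426.1, via ring-A quinone tautomer 32 (not isolated)
Conditions: BBr3 (excess), CH2Cl2, −78 °C → rt; H2O
Reagents that add atoms: none
Why: Lewis-acid ether cleavage with BBr3 removes five methyl groups and the ethyl group, the C2–O–C3' ether survives because C2 is tertiary and flanked by two carbonyl groups (no substitution pathway), and the released 32 is the naphthazarin tautomer of 33.

Compound list
1 | 2,4,5-trimethoxybenzoic acid | OC(=O)c1cc(OC)c(OC)cc1OC | starting material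
2 | 2,4,5-trimethoxybenzoyl chloride | ClC(=O)c1cc(OC)c(OC)cc1OC | intermediate
3 | N,N-diethyl-2,4,5-trimethoxybenzamide | CCN(CC)C(=O)c1cc(OC)c(OC)cc1OC | intermediate
4 | (E)-1-bromopent-2-ene | CC/C=C/CBr | starting material
5 | 6-lithio-N,N-diethyl-2,4,5-trimethoxybenzamide | CCN(CC)C(=O)c1c([Li])c(OC)c(OC)cc1OC | intermediate
6 | [2-(diethylcarbamoyl)-3,5,6-trimethoxyphenyl]zinc chloride | CCN(CC)C(=O)c1c([Zn]Cl)c(OC)c(OC)cc1OC | intermediate
7 | N,N-diethyl-3,4,6-trimethoxy-2-[(2E)-pent-2-en-1-yl]benzamide | CC/C=C/Cc1c(OC)c(OC)cc(OC)c1C(=O)N(CC)CC | intermediate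
8 | 2-ethyl-5,6,8-trimethoxynaphthalen-1-ol | CCc1ccc2c(OC)c(OC)cc(OC)c2c1O | intermediate
9 | (2R)-2-ethyl-2-hydroxy-5,6,8-trimethoxynaphthalen-1(2H)-one | O[C@]1(CC)C=Cc2c(OC)c(OC)cc(OC)c2C1=O | intermediate
10 | 2-fluoro-1,4-dimethoxybenzene | COc1ccc(OC)c(F)c1 | starting material
11 | iodoethane | CCI | starting material
12 | 2-fluoro-3,6-dimethoxyphenyllithium | COc1ccc(OC)c([Li])c1F | intermediate
13 | 2-ethyl-3-fluoro-1,4-dimethoxybenzene | CCc1c(F)c(OC)ccc1OC | intermediate
14 | 2-ethyl-3-fluoro-1,4-benzoquinone | CCC1=C(F)C(=O)C=CC1=O | intermediate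
15 | potassium alkoxide of 9 | [K+].[O-][C@]1(CC)C=Cc2c(OC)c(OC)cc(OC)c2C1=O | intermediate
16 | 2-ethyl-3-{[(2R)-2-ethyl-5,6,8-trimethoxy-1-oxo-1,2-dihydronaphthalen-2-yl]oxy}-1,4-benzoquinone | CCC1=C(O[C@]2(CC)C=Cc3c(OC)c(OC)cc(OC)c3C2=O)C(=O)C=CC1=O | intermediate
17 | (2R)-2-(4-bromo-2-ethyl-3,6-dihydroxyphenoxy)-2-ethyl-5,6,8-trimethoxynaphthalen-1(2H)-one | CCc1c(O)c(Br)cc(O)c1O[C@]2(CC)C=Cc3c(OC)c(OC)cc(OC)c3C2=O | intermediate
18 | (2R)-2-(4-bromo-2-ethyl-3,6-dimethoxyphenoxy)-2-ethyl-5,6,8-trimethoxynaphthalen-1(2H)-one | CCc1c(OC)c(Br)cc(OC)c1O[C@]2(CC)C=Cc3c(OC)c(OC)cc(OC)c3C2=O | intermediate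
19 | (2R,3S,4S)-2-(4-bromo-2-ethyl-3,6-dimethoxyphenoxy)-2-ethyl-3,4-dihydroxy-5,6,8-trimethoxy-3,4-dihydronaphthalen-1(2H)-one (cis-diol anti to the aryloxy group) | CCc1c(OC)c(Br)cc(OC)c1O[C@]2(CC)[C@@H](O)[C@@H](O)c3c(OC)c(OC)cc(OC)c3C2=O | intermediate
20 | (1S,2S,3S,4S)-2-(4-bromo-2-ethyl-3,6-dimethoxyphenoxy)-2-ethyl-5,6,8-trimethoxy-1,2,3,4-tetrahydronaphthalene-1,3,4-triol (C1–OH cis to the aryloxy group) | CCc1c(OC)c(Br)cc(OC)c1O[C@]2(CC)[C@@H](O)[C@@H](O)c3c(OC)c(OC)cc(OC)c3[C@@H]2O | intermediate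
21 | 1-bromo-3-ethyl-2,5-dimethoxy-4-[B(TES)3-oxy]benzene | CCc1c(OC)c(Br)cc(OC)c1O[C@]2(CC)[C@@H](O[Si](CC)(CC)CC)[C@@H](O[Si](CC)(CC)CC)c3c(OC)c(OC)cc(OC)c3[C@@H]2O[Si](CC)(CC)CC | intermediate
22 | hexacarbonylchromium | O=C=[Cr](=C=O)(=C=O)(=C=O)(=C=O)=C=O | starting material
23 | 3-ethyl-2,5-dimethoxy-4-[B(TES)3-oxy]phenyllithium | CCc1c(OC)c([Li])cc(OC)c1O[C@]2(CC)[C@@H](O[Si](CC)(CC)CC)[C@@H](O[Si](CC)(CC)CC)c3c(OC)c(OC)cc(OC)c3[C@@H]2O[Si](CC)(CC)CC | intermediate
24 | lithium pentacarbonyl{[3-ethyl-2,5-dimethoxy-4-(B(TES)3-oxy)phenyl]carbonyl}chromate | [Li]OC(c1cc(OC)c(O[C@]2(CC)[C@@H](O[Si](CC)(CC)CC)[C@@H](O[Si](CC)(CC)CC)c3c(OC)c(OC)cc(OC)c3[C@@H]2O[Si](CC)(CC)CC)c(CC)c1OC)=[Cr](=C=O)(=C=O)(=C=O)(=C=O)=C=O | intermediate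
25 | pentacarbonyl{[3-ethyl-2,5-dimethoxy-4-(B(TES)3-oxy)phenyl](methoxy)carbene}chromium | COC(c1cc(OC)c(O[C@]2(CC)[C@@H](O[Si](CC)(CC)CC)[C@@H](O[Si](CC)(CC)CC)c3c(OC)c(OC)cc(OC)c3[C@@H]2O[Si](CC)(CC)CC)c(CC)c1OC)=[Cr](=C=O)(=C=O)(=C=O)(=C=O)=C=O | intermediate
26 | ethoxyacetylene | C#COCC | starting material
27 | tricarbonylchromium η6 complex of 28 (the η6 bond to ring A is written as a dot) | CCc1c(O[C@]2(CC)[C@@H](O[Si](CC)(CC)CC)[C@@H](O[Si](CC)(CC)CC)c3c(OC)c(OC)cc(OC)c3[C@@H]2O[Si](CC)(CC)CC)c(OC)c2c(O)c(OCC)cc(OC)c2c1OC.O=C=[Cr](=C=O)=C=O | intermediate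
28 | 6'-ethoxy-2'-ethyl-1',4',8'-trimethoxy-3'-[B(TES)3-oxy]naphthalen-5'-ol | CCc1c(O[C@]2(CC)[C@@H](O[Si](CC)(CC)CC)[C@@H](O[Si](CC)(CC)CC)c3c(OC)c(OC)cc(OC)c3[C@@H]2O[Si](CC)(CC)CC)c(OC)c2c(O)c(OCC)cc(OC)c2c1OC | intermediate
29 | 6'-ethoxy-2'-ethyl-1',4'-dimethoxy-3'-[B(TES)3-oxy]naphthalene-5',8'-dione | CCc1c(O[C@]2(CC)[C@@H](O[Si](CC)(CC)CC)[C@@H](O[Si](CC)(CC)CC)c3c(OC)c(OC)cc(OC)c3[C@@H]2O[Si](CC)(CC)CC)c(OC)c2C(=O)C(OCC)=CC(=O)c2c1OC | intermediate
30 | 1,3,4-triol obtained from 29 by loss of the three silyl groups, (1S,2S,3S,4S) | CCc1c(O[C@]2(CC)[C@@H](O)[C@@H](O)c3c(OC)c(OC)cc(OC)c3[C@@H]2O)c(OC)c2C(=O)C(OCC)=CC(=O)c2c1OC | intermediate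
31 | (2S)-2-[(6'-ethoxy-2'-ethyl-1',4'-dimethoxy-5',8'-dioxo-5',8'-dihydronaphthalen-3'-yl)oxy]-2-ethyl-5,6,8-trimethoxynaphthalene-1,3,4(2H)-trione | CCc1c(O[C@]2(CC)C(=O)C(=O)c3c(OC)c(OC)cc(OC)c3C2=O)c(OC)c2C(=O)C(OCC)=CC(=O)c2c1OC | intermediate
32 | ring-A quinone tautomer of the target (1',4',6'-trihydroxy-5',8'-dione form), (2S) | CCc1c(O[C@]2(CC)C(=O)C(=O)c3c(O)c(O)cc(O)c3C2=O)c(O)c2C(=O)C(O)=CC(=O)c2c1O | intermediate
33 | CNP0325426.1, (2S)-2-ethyl-2-[(2'-ethyl-5',6',8'-trihydroxy-1',4'-dioxo-1',4'-dihydronaphthalen-3'-yl)oxy]-5,6,8-trihydroxynaphthalene-1,3,4(2H)-trione | CCC1=C(O[C@]2(CC)C(=O)C(=O)c3c(O)c(O)cc(O)c3C2=O)C(=O)c2c(O)c(O)cc(O)c2C1=O | target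

Total step count: 18. Longest linear sequence: 16 (steps 1–4 and 7–18). Steps 5 and 6 form the short branch.

Steps most likely to fail

1. **Step 14.**
   - What may go wrong: after insertion of the ynol ether the new carbene carbon is stabilised by its ethoxy group, so carbonyl migration may stall. The electron-rich alkyne may also oligomerise at the metal before the ring closes.
   - Fallback: the oxygen at C6' is brought in through boron instead of an ynol ether. Setting out from 25, benzannulation with the electron-poor terminal alkyne 2-ethynyl-4,4,5,5-tetramethyl-1,3,2-dioxaborolane is used. This is a known class of partner whose boryl group is likewise placed next to the carbonyl-derived carbon, and it gives the 6'-(pinacolboryl)naphthol F1. NaBO3·4H2O in THF/H2O turns C–B into C–OH and gives the 5',6'-diol F2. PhI(OAc)2 in aqueous MeCN gives the 6'-hydroxy-5',8'-quinone F3. EtI with K2CO3 in DMF then ethylates the acidic hydroxyquinone, which rejoins the route at 29.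

2. **Step 7.**
   - What may go wrong: attack of the hindered alkoxide at the unsubstituted quinone carbons, electron transfer to the quinone, or deprotonation of the quinone ethyl group may outrun displacement of fluoride.
   - Fallback: an arene SNAr replaces the quinone substitution, with bromine already in place. Commercial 3-fluoroanisole is lithiated between fluorine and methoxy (n-BuLi, THF, −78 °C) and ethylated with EtI to 2-ethyl-1-fluoro-3-methoxybenzene F4. Rieche formylation (Cl2CHOMe, TiCl4, CH2Cl2) para to methoxy gives 3-ethyl-2-fluoro-4-methoxybenzaldehyde F5. Bromination (Br2, AcOH) ortho to methoxy and meta to formyl gives 5-bromo-3-ethyl-2-fluoro-4-methoxybenzaldehyde F6. Setting out from 9, its alkoxide 15 displaces the ortho-formyl-activated fluoride of F6 (THF/DMF, 0 °C → rt) to give the aryl ether aldehyde F7. Dakin-type oxidation (H2O2, cat. (PhSe)2, CH2Cl2) gives the aryl formate F8, and mild hydrolysis (KHCO3, aq. MeOH) gives the phenol F9. MeI with K2CO3 methylates it, which rejoins the route at 18 and bypasses 16 and 17.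

3. **Step 4.**
   - What may go wrong: poor facial discrimination by the chiral reagent on this peri-methoxy naphthol, or over-oxidation of the electron-rich ring.
   - Fallback: racemic oxidation followed by resolution. Setting out from 8, achiral stabilised IBX in THF gives the racemic ketol F10. It is resolved by preparative supercritical-fluid chromatography on a polysaccharide chiral phase. The R enantiomer is 9, where the route is rejoined, and the S enantiomer F11 is set aside.

Further compounds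
F1 | step 14 | 2'-ethyl-1',4',8'-trimethoxy-6'-(4,4,5,5-tetramethyl-1,3,2-dioxaborolan-2-yl)-3'-[B(TES)3-oxy]naphthalen-5'-ol | CCc1c(O[C@]2(CC)[C@@H](O[Si](CC)(CC)CC)[C@@H](O[Si](CC)(CC)CC)c3c(OC)c(OC)cc(OC)c3[C@@H]2O[Si](CC)(CC)CC)c(OC)c2c(O)c(B3OC(C)(C)C(C)(C)O3)cc(OC)c2c1OC
F2 | step 14 | 2'-ethyl-1',4',8'-trimethoxy-3'-[B(TES)3-oxy]naphthalene-5',6'-diol | CCc1c(O[C@]2(CC)[C@@H](O[Si](CC)(CC)CC)[C@@H](O[Si](CC)(CC)CC)c3c(OC)c(OC)cc(OC)c3[C@@H]2O[Si](CC)(CC)CC)c(OC)c2c(O)c(O)cc(OC)c2c1OC
F3 | step 14 | 2'-ethyl-6'-hydroxy-1',4'-dimethoxy-3'-[B(TES)3-oxy]naphthalene-5',8'-dione | CCc1c(O[C@]2(CC)[C@@H](O[Si](CC)(CC)CC)[C@@H](O[Si](CC)(CC)CC)c3c(OC)c(OC)cc(OC)c3[C@@H]2O[Si](CC)(CC)CC)c(OC)c2C(=O)C(O)=CC(=O)c2c1OC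
F4 | step 7 | 2-ethyl-1-fluoro-3-methoxybenzene | CCc1c(F)cccc1OC
F5 | step 7 | 3-ethyl-2-fluoro-4-methoxybenzaldehyde | CCc1c(F)c(C=O)ccc1OC
F6 | step 7 | 5-bromo-3-ethyl-2-fluoro-4-methoxybenzaldehyde | CCc1c(F)c(C=O)cc(Br)c1OC
F7 | step 7 | 5-bromo-3-ethyl-2-{[(2R)-2-ethyl-5,6,8-trimethoxy-1-oxo-1,2-dihydronaphthalen-2-yl]oxy}-4-methoxybenzaldehyde | CCc1c(OC)c(Br)cc(C=O)c1O[C@]2(CC)C=Cc3c(OC)c(OC)cc(OC)c3C2=O
F8 | step 7 | 5-bromo-3-ethyl-2-{[(2R)-2-ethyl-5,6,8-trimethoxy-1-oxo-1,2-dihydronaphthalen-2-yl]oxy}-4-methoxyphenyl formate | CCc1c(OC)c(Br)cc(OC=O)c1O[C@]2(CC)C=Cc3c(OC)c(OC)cc(OC)c3C2=O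
F9 | step 7 | (2R)-2-(4-bromo-2-ethyl-6-hydroxy-3-methoxyphenoxy)-2-ethyl-5,6,8-trimethoxynaphthalen-1(2H)-one | CCc1c(OC)c(Br)cc(O)c1O[C@]2(CC)C=Cc3c(OC)c(OC)cc(OC)c3C2=O
F10 | step 4 | racemic 2-ethyl-2-hydroxy-5,6,8-trimethoxynaphthalen-1(2H)-one | CCC1(O)C=Cc2c(OC)c(OC)cc(OC)c2C1=O
F11 | step 4 | (2S)-2-ethyl-2-hydroxy-5,6,8-trimethoxynaphthalen-1(2H)-one | O[C@@]1(CC)C=Cc2c(OC)c(OC)cc(OC)c2C1=O
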